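Early in each flask a molecule of starting material already faces its forks, so I followed one through them.

| setting | cedar | birch | elm |
|---|---|---|---|
| starting material | 0.80 M | 0.80 M | 0.80 M |
| partner | 1.60 M | 1.60 M | 1.60 M |
| temperature | 75 °C | 50 °C | 25 °C |
| time | 4.0 h | 4.0 h | 4.0 h |

    starting material + partner → intermediate + by-product (k1 = 0.77 L mol⁻¹ h⁻¹, Ea1 = 67.0 kJ mol⁻¹)
    intermediate → target (k2 = 1.3 h⁻¹, Ea2 = 95.0 kJ mol⁻¹)
    starting material ⇌ dormant form (K3 = 2.1, k3 = 0.24 h⁻¹, Ea3 = 89.0 kJ mol⁻¹, ΔH3 = 6.00 kJ mol⁻¹)
    target ⇌ isomer of the product (K4 = 2.6, k4 = 0.58 h⁻¹, Ea4 = 84.0 kJ mol⁻¹, ΔH4 = 3.00 kJ mol⁻¹)
    partner → decomposed reagent (k5 = 0.18 h⁻¹, Ea5 = 95.0 kJ mol⁻¹)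
    (constants at 25 °C)

- the flask with the highest amount of target, in percent of the starting material charged ("all alike" if they lie within 1.5 percentage points) (cedar / birch / elm / all alike)
- final target, as a percentage of the starting material charged, in cedar
- final target, as a percentage of the starting material charged, in birch
- final target, as a percentage of the starting material charged, in elm

- all constants are for 25 °C and move with temperature by the activation energies and enthalpies

The partner comes first. It is charged at twice the starting material, but it also decomposes on its own. The activation energy of that loss is higher than that of the productive step, so I expected heating to waste partner. The dormant form's step also outruns the productive step in activation energy, by 22.0 kJ mol⁻¹, so heating should hold back starting material as well. I did not integrate these races, so my reckoning leaves the conversion x open. Each molecule through the first step leaves one by-product, so x is c(by-product) over the charged c(starting material).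

The last fork I could reckon. In birch, the target and its isomer relax in 0.0643 h, far shorter than the 4.0 h run, so the pair is under thermodynamic control. A molecule in it is target with the chance one over one plus the equilibrium constant at that temperature, which is 25.9% in birch. This target share of the pair gives target as x times the share once the intermediate has gone. The share is 24.4% in cedar and 27.8% in elm, so it is slightly higher in the cooler flask. But elm's pair relaxes more slowly, in 0.863 h, about as long as the first step's time at the charged partner. So I expected elm's target to lag above x times its share, and with the heating losses expected above I put elm highest.

The forecast also named elm, with 11.2% in cedar, 16.4% in birch and 26.5% in elm. One of its grounds was: “The isomer equilibrium then leaves only about a quarter of that as target when hot”.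

The simulation gave elm as the highest, with 11.1% in cedar, 16.8% in birch and 29.9% in elm. Birch ended with 0.518 M of by-product, so x was 64.7%, and multiplying by the share 25.9% gives 16.8% of target. The neighbouring flask was birch with 0.40 M of partner. It ended with 0.178 M of by-product, so x was 22.2%. The same share gives 5.75%, and that flask held 5.77% of target.

Its constants are invented; what happens was integrated by code.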